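## Structural features

The target is a diaryl ether without stereocentres, so no stereocentres stand next to each other. Ring A is a methyl 2,4-dihydroxybenzoate (ester carbon on C1) that carries the ether oxygen at C6. Ring B is a fully substituted benzene: ether oxygen at C1, free hydroxyl at C2, 3-methylbut-2-enyl (prenyl) groups at C3 and C4, methoxy groups at C5 and C6. All four positions ortho to the ether oxygen are substituted (ester and H-bearing carbon on ring A, hydroxyl and methoxy on ring B), so this bond is hard to make by a coupling of two finished rings. Ring B is a hydroquinone monomethyl ether (C2–OH para to C5–OMe) and is easily oxidised to the quinone. The two trisubstituted alkenes do not tolerate electrophilic oxidants, and under acid the C3 prenyl group can close onto the C2 hydroxyl to a chroman. The real difficulty is ring B: two adjacent prenyl groups must be placed, and four oxygens must be told apart (C1 arylated, C2 free, C5 and C6 methylated). The key step exploits the fact that the ring A carboxyl carbon and the ring B C2 oxygen are both ortho to the ether oxygen. Joining them gives a seven-membered lactone (a depsidone), and removing that oxygen gives a xanthone whose carbonyl carbon is the ester carbon.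

## Logic of the disconnections

**29 to 27 (through 28).** The two acetal C–O bonds on ring A and the ester O–CH3 bond are cut, and the acyl carbon is rejoined to the ring B C2 oxygen. In 27 the hydroxyl that must end free is held as an aryl ester, so it is distinguished from its para partner without a protecting group. The forward step needs methoxide to open the crowded aryl ester, and acid that removes the acetals without touching the prenyl alkene beside the freed C2 phenol.

**27 to 26.** The O–CH3 bond at ring B C5 is cut. 26 has a single free hydroxyl, so the methylation has no selectivity problem. The lactone must survive carbonate and iodomethane.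

**26 to 24 (key disconnection).** The oxygen between the carbonyl carbon and ring B is removed, i.e. the ring B C2–O bond is cut and the carbon–carbon bond restored. This turns the seven-membered lactone into a planar xanthone and lowers ring B from four oxygens to three, so the C2 oxygen never has to be carried or protected. The atom mapping of 24 onto 26 and 29 was checked (xanthone C8a, C6 and C5 become ring B C2, C5 and C6) and both structures are kept as they stand. The forward step needs a nucleophilic peroxide to add to a deactivated carbonyl, and ring B rather than ring A to migrate. This is why 24 has a free C6 hydroxyl while the ring A oxygens are capped.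

**24 to 22.** The aryl–CH2 bond at C7 is cut and reconnected as an O6–C(tertiary) ether (retro-Claisen). The same group then does two jobs: it masks the C6 oxygen during ring assembly, where a free phenol para to the ester would itself be arylated, and it delivers the second prenyl group while freeing the hydroxyl needed by the key step. The [3,3] shift must be faster than ionisation of the tertiary allyl ether.

**22 to 11 and 20 (through 21).** The O10–C4a and C9–C9a bonds are cut. The crowded diaryl ether and the ketone then come from one convergent aryne annulation instead of a coupling of hindered partners. The phenoxide of 11 must add to 21 at the carbon remote from the flanking acetal oxygen, and the aryl anion must reach an ester that sits between the new ether and a prenyl group.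

**11 to 8 and 10 (10 from 9).** The O–C(tertiary) bond is cut. Only the hydroxyl of 8 that is not chelated to the ester should react, and attack must occur at the tertiary end of the allyl unit.

**8 to 7 to 5.** The aryl–CO2Me bond is cut and the phenols are returned to their acetals. 5 is symmetrical, so either free ring position gives the same product. Lithiation must occur on the ring and not at the benzylic, allylic CH2.

**5 to 3 and 4, 3 to 2, 2 to 1.** The aryl–CH2 bond of the prenyl group that ends next to the carbonyl is cut, then the C–B bond, then the acetals. This carbon is meta to both oxygens and is reached neither by electrophilic substitution nor by ortho-metalation. Metalating an ester beside an existing prenyl group is not reliable, so this group is installed first, on a symmetrical ring, by sterically controlled borylation. The coupling must give the linear prenyl isomer.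

**20 to 18 to 14 to 13 to 12.** The O–S bond, the C–Si bond, the carbamate and two acetals are cut, back to a symmetrical triol. Lithiation must occur between the carbamate and an acetal oxygen and not between the two acetal oxygens, and the first step is a statistical bis-protection.

## Other disconnections considered

**Alternative 1:** The cut runs through ring A itself (C1–C2 and C5–C6), leaving ring B attached through its ether oxygen to a three-carbon ynoate.
- Forward step: 1-methoxy-1,3-bis(trimethylsilyloxy)buta-1,3-diene A2 would add to methyl 3-aryloxypropiolate A1, CH2 terminus to the oxygen-bearing alkyne carbon and ketene acetal carbon to the ester-bearing carbon. Loss of methanol and desilylation would aromatise to A3, the target with its ring B C2 hydroxyl as MOM ether.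
- In favour: ring A would arrive with ester and both hydroxyls in place and unprotected, the crowded ether is never made by a coupling, and the polarity of both partners fixes the orientation. In protecting-group economy on ring A this is better than the chosen plan, and in convergence it is its equal.
- Against: A1 is an ynol ether of a doubly ortho-substituted, electron-rich phenol, which is hard to prepare and handle. The aryloxy donor lowers the reactivity of the alkyne, so a stepwise Michael addition that stops before ring closure is likely. The complete ring B, with four differentiated oxygens and both prenyl groups, must be made beforehand, which is the part of the problem the chosen route avoids by drawing the C2 oxygen from the xanthone carbonyl.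
- Comparison: neither key step has direct precedent on such substrates, so the two are level on mechanism. Alternative 1 needs one step after its key step against two here, but more steps for ring B, so the totals would probably be level or worse.

**Alternative 2:** Both aryl–CH2 bonds of ring B are cut.
- Forward step: heating the bis(1,1-dimethylallyl) ether A4 should cause two aromatic Claisen shifts, from the C2 oxygen to C3 and from the C5 oxygen to C4, each into the only free ortho position, giving the hydroquinone A5.
- In favour: both shifts are established chemistry, so on mechanistic security its key step is better than the chosen one. Both prenyl groups come from one operation, and no borylation or lithiation beside a prenyl group is needed.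
- Against: A5 is an air-sensitive hydroquinone whose two hydroxyls must still be told apart. This needs cleavage of the silylethyl ester and lactonisation onto the C2 oxygen, which arrives at the same depsidone 26 and the same end-game (four steps after the key step against two). The tertiary allyl ethers of an electron-rich hydroquinone ionise easily. The crowded ether of A4 must still be formed by coupling hindered partners, which the aryne annulation avoids.
- Comparison: structurally the two plans are equal in relying on the depsidone to distinguish the C2 and C5 oxygens. Alternative 2 is safer at its key step but longer afterwards and no shorter before it.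

**Alternative 3:** The O–C6 and C1–carboxyl bonds of ring A are cut.
- Forward step: CsF would release aryne 21 from 20 (the same aryne as in the chosen route), the phenoxide of A6 would add at the carbon remote from the flanking acetal oxygen, and the aryl anion would take up carbon dioxide to give acid A7.
- In favour: it is the most convergent plan and on that point better than the chosen one. It uses the same regiochemical rule for the aryne (equal) and needs no oxygen insertion and no lactone. Two steps follow the key step (esterification, acetal cleavage), equal to the chosen plan.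
- Against: A6 presupposes ring B with all four oxygens differentiated and both prenyl groups in place. The crowded aryl anion may be protonated before it captures carbon dioxide. Carbon dioxide can tie up the phenoxide reversibly as a carbonate. Capture of aryne-derived anions by carbon dioxide is established for nitrogen nucleophiles rather than for phenoxides.
- Comparison: mechanistically both key steps are unproven. Alternative 3 moves the difficulty into the synthesis of A6, whereas the chosen plan keeps ring B at three oxygens until the last stages.

Key step: step 14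

Assumption: 2-methoxybenzene-1,3-diol 1 is taken as a catalogue compound; it already carries the methyl ether that becomes the ring B C6 methoxy group, so no selective methylation of a 1,2,3-triol is needed.

## Route

Step 1
Reactants: 1 2-methoxybenzene-1,3-diol (2-methoxyresorcinol)
Product: 2 2-methoxy-1,3-bis(methoxymethoxy)benzene
Conditions: MOMCl (2.5 equiv), i-Pr2NEt, CH2Cl2, 0 °C → rt
Reagents that add atoms: chloromethyl methyl ether, COCCl
Why: Williamson-type O-alkylation of both phenols; the MOM ethers tolerate borylation, organolithium and fluoride and later direct the ring lithiation.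

Step 2
Reactants: 2 2-methoxy-1,3-bis(methoxymethoxy)benzene
Product: 3 2-[4-methoxy-3,5-bis(methoxymethoxy)phenyl]-4,4,5,5-tetramethyl-1,3,2-dioxaborolane
Conditions: [Ir(OMe)(cod)]2 (cat.), 4,4'-di-tert-butyl-2,2'-bipyridine (cat.), B2pin2 (1.0 equiv), cyclohexane, 80 °C
Reagents that add atoms: bis(pinacolato)diboron, CC1(C)OB(OC1(C)C)B1OC(C)(C)C(C)(C)O1
Why: Sterically controlled iridium-catalysed C–H borylation; in a 1,2,3-trisubstituted benzene only C5 has two hydrogen neighbours, so boron enters meta to both MOM ethers.

Step 3
Reactants: 3 2-[4-methoxy-3,5-bis(methoxymethoxy)phenyl]-4,4,5,5-tetramethyl-1,3,2-dioxaborolane; 4 1-bromo-3-methylbut-2-ene (prenyl bromide)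
Product: 5 2-methoxy-1,3-bis(methoxymethoxy)-5-(3-methylbut-2-enyl)benzene
Conditions: Pd(PPh3)4 (5 mol%), CsF (anhydrous), THF, 65 °C
Reagents that add atoms: none
Why: Suzuki–Miyaura allylation; reductive elimination from the aryl prenyl palladium intermediate at the unsubstituted terminus should give the linear prenyl arene, and anhydrous fluoride activation avoids hydrolysis of 4.

Step 4
Reactants: 5 2-methoxy-1,3-bis(methoxymethoxy)-5-(3-methylbut-2-enyl)benzene
Product: 7 methyl 3-methoxy-2,4-bis(methoxymethoxy)-6-(3-methylbut-2-enyl)benzoate, via aryllithium 6 (not isolated)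
Conditions: n-BuLi, TMEDA, THF, −20 → 0 °C; then cannulated into ClCO2Me (3 equiv), THF, −78 °C → rt
Reagents that add atoms: methyl chloroformate, COC(=O)Cl
Why: Directed ortho-metalation; each MOM ether has one free ortho position and the two are equivalent by symmetry, and inverse quench gives a doubly ortho-substituted benzoate that resists a second addition.

Step 5
Reactants: 7 methyl 3-methoxy-2,4-bis(methoxymethoxy)-6-(3-methylbut-2-enyl)benzoate
Product: 8 methyl 2,4-dihydroxy-3-methoxy-6-(3-methylbut-2-enyl)benzoate
Conditions: HCl (3 M in MeOH), rt
Reagents that add atoms: none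
Why: Acid-catalysed acetal exchange with methanol; no phenol stands next to the prenyl group here, so chroman formation is not possible at this stage.

Step 6
Reactants: 9 2-methylbut-3-en-2-ol
Product: 10 tert-butyl 2-methylbut-3-en-2-yl carbonate
Conditions: n-BuLi, THF, −78 → 0 °C; then Boc2O, 0 °C → rt
Reagents that add atoms: di-tert-butyl dicarbonate, CC(C)(C)OC(=O)OC(=O)OC(C)(C)C
Why: Acylation of the lithium alkoxide by the dicarbonate; a standard preparation of tertiary allyl carbonates.

Step 7
Reactants: 8 methyl 2,4-dihydroxy-3-methoxy-6-(3-methylbut-2-enyl)benzoate; 10 tert-butyl 2-methylbut-3-en-2-yl carbonate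
Product: 11 methyl 2-hydroxy-3-methoxy-4-(2-methylbut-3-en-2-yloxy)-6-(3-methylbut-2-enyl)benzoate
Conditions: Pd(PPh3)4 (5 mol%), 4 Å MS, THF, 0 °C → rt
Reagents that add atoms: none
Why: Decarboxylative Tsuji–Trost O-allylation; under kinetic control at low temperature the phenoxide attacks the tertiary terminus of the 1,1-dimethylallyl palladium complex, and only the C4 hydroxyl reacts because the C2 hydroxyl is chelated to the ester.

Step 8
Reactants: 12 benzene-1,3,5-triol (phloroglucinol)
Product: 13 3,5-bis(methoxymethoxy)phenol
Conditions: MOMCl (2.0 equiv), i-Pr2NEt, DMF, 0 °C → rt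
Reagents that add atoms: chloromethyl methyl ether, COCCl
Why: Statistical Williamson-type bis-alkylation of a symmetrical triol; the mono- and tris-ethers are separable and can be returned to 12 by acid.

Step 9
Reactants: 13 3,5-bis(methoxymethoxy)phenol
Product: 14 3,5-bis(methoxymethoxy)phenyl N-isopropylcarbamate
Conditions: i-PrNCO, Et3N (cat.), CH2Cl2, rt
Reagents that add atoms: isopropyl isocyanate, CC(C)N=C=O
Why: Base-catalysed addition of the phenol to the isocyanate; the secondary carbamate is a strong metalation director that can later be removed under mild base.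

Step 10
Reactants: 14 3,5-bis(methoxymethoxy)phenyl N-isopropylcarbamate
Product: 18 3,5-bis(methoxymethoxy)-2-(trimethylsilyl)phenyl N-isopropylcarbamate, via N-silyl carbamate 15 (not isolated), via lithiated carbamate 16 (not isolated), via C-silyl N-silyl carbamate 17 (not isolated)
Conditions: TBSOTf, TMEDA, Et2O, 0 °C → rt; n-BuLi (2 equiv), TMEDA, −78 °C; TMSCl, −78 °C → rt; aq. NaHSO4
Reagents that add atoms: chlorotrimethylsilane, C[Si](C)(C)Cl
Why: Directed ortho-metalation of the carbamate after temporary N-silylation; the carbamate is the stronger director and the position between it and a MOM ether is doubly activated, so lithiation there should beat the position between the two MOM ethers. The N–Si bond is lost on acidic work-up.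

Step 11
Reactants: 18 3,5-bis(methoxymethoxy)-2-(trimethylsilyl)phenyl N-isopropylcarbamate
Product: 20 3,5-bis(methoxymethoxy)-2-(trimethylsilyl)phenyl trifluoromethanesulfonate, via phenol 19 (not isolated)
Conditions: Et2NH, DBU, MeCN, 40 °C; then PhNTf2, rt
Reagents that add atoms: N-phenylbis(trifluoromethanesulfonimide), O=S(=O)(N(c1ccccc1)S(=O)(=O)C(F)(F)F)C(F)(F)F
Why: E1cB cleavage of the secondary carbamate (the isocyanate is trapped by diethylamine) and triflation of the phenoxide in the same flask; a standard route to ortho-silylaryl triflate aryne precursors.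

Step 12
Reactants: 11 methyl 2-hydroxy-3-methoxy-4-(2-methylbut-3-en-2-yloxy)-6-(3-methylbut-2-enyl)benzoate; 20 3,5-bis(methoxymethoxy)-2-(trimethylsilyl)phenyl trifluoromethanesulfonate
Product: 22 5-methoxy-1,3-bis(methoxymethoxy)-6-(2-methylbut-3-en-2-yloxy)-8-(3-methylbut-2-enyl)-9H-xanthen-9-one, via aryne 21 (not isolated)
Conditions: 20 (1.3 equiv), CsF (4 equiv), THF, 65 °C
Reagents that add atoms: none
Why: Aryne–salicylate annulation (tandem aryne insertion and intramolecular acyl substitution); the phenoxide of 11 adds to 21 at the carbon remote from the flanking MOM ether, and the aryl anion, stabilised by that ether, attacks the neighbouring ester through a six-membered transition state and expels methoxide. The tertiary allyl ether keeps the second phenol from being arylated.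

Step 13
Reactants: 22 5-methoxy-1,3-bis(methoxymethoxy)-6-(2-methylbut-3-en-2-yloxy)-8-(3-methylbut-2-enyl)-9H-xanthen-9-one
Product: 24 6-hydroxy-5-methoxy-1,3-bis(methoxymethoxy)-7,8-bis(3-methylbut-2-enyl)-9H-xanthen-9-one, via dienone 23 (not isolated)
Conditions: PhMe, 120 °C (sealed tube)
Reagents that add atoms: none
Why: Aromatic Claisen rearrangement; C7 is the only free position ortho to O6 (C5 carries the methoxy group), the [3,3] shift turns the 1,1-dimethylallyl unit into a prenyl group, and tautomerisation of 23 frees the C6 hydroxyl needed in the key step.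

Step 14
Reactants: 24 6-hydroxy-5-methoxy-1,3-bis(methoxymethoxy)-7,8-bis(3-methylbut-2-enyl)-9H-xanthen-9-one
Product: 26 7-hydroxy-6-methoxy-1,3-bis(methoxymethoxy)-8,9-bis(3-methylbut-2-enyl)-11H-dibenzo[b,e][1,4]dioxepin-11-one, via peroxy adduct 25 (not isolated)
Conditions: urea·H2O2 (4 equiv), Cs2CO3 (2.5 equiv), THF/DMF, 0 °C → rt, Ar; aq. NaHSO3, pH 5 buffer
Reagents that add atoms: urea–hydrogen peroxide adduct, NC(N)=O.OO
Why: Proposed new method: CsOOH, formed from urea–hydrogen peroxide and Cs2CO3, should add to C9 of the phenoxide of 24 to give the tetrahedral adduct 25, which collapses by a Criegee-type 1,2-shift of the ring B carbon C8a from C9 to the proximal peroxide oxygen with loss of hydroxide. The closest known reaction types are the Dakin oxidation of para-hydroxyaryl ketones, of which this is a ring-fused case, and the Baeyer–Villiger ring expansion of cyclic diaryl ketones. The seven-membered lactone is not formed by a cyclisation event but by ring expansion, one oxygen being inserted into the C9–C8a bond of the six-membered pyranone, so no ring-closure rule applies. No stereocentre is formed. Addition to the doubly vinylogous carbonyl is expected to be the slow step; it should be helped by relief of the peri strain between the C1 MOM ether, the carbonyl and the C8 prenyl group on pyramidalisation and by the alpha-effect nucleophile in a dipolar aprotic medium. Ring B must migrate and not ring A, which the C6 phenoxide para to C8a should secure, since the oxygens of ring A are capped as base-stable MOM ethers. Nucleophilic peroxide does not epoxidise the isolated prenyl alkenes, acetonitrile is avoided so that no peroxyimidic acid can form, and the absence of methanol and aqueous hydroxide should spare the doubly ortho-substituted aryl ester, which masks the C2 oxygen for the next step.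

Step 15
Reactants: 26 7-hydroxy-6-methoxy-1,3-bis(methoxymethoxy)-8,9-bis(3-methylbut-2-enyl)-11H-dibenzo[b,e][1,4]dioxepin-11-one
Product: 27 6,7-dimethoxy-1,3-bis(methoxymethoxy)-8,9-bis(3-methylbut-2-enyl)-11H-dibenzo[b,e][1,4]dioxepin-11-one
Conditions: MeI, K2CO3, acetone, rt
Reagents that add atoms: iodomethane, CI
Why: Williamson methylation of the only free hydroxyl; the ring B C2 oxygen is held in the lactone, so no selectivity question arises.

Step 16
Reactants: 27 6,7-dimethoxy-1,3-bis(methoxymethoxy)-8,9-bis(3-methylbut-2-enyl)-11H-dibenzo[b,e][1,4]dioxepin-11-one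
Product: 29 methyl 2,4-dihydroxy-6-[2-hydroxy-5,6-dimethoxy-3,4-bis(3-methylbut-2-enyl)phenoxy]benzoate (4-methylhydroatrovirinone), via methyl ester 28 (not isolated)
Conditions: NaOMe (1.5 equiv), MeOH/THF, 0 °C → rt; then HCl (to 2 M), MeOH, rt
Reagents that add atoms: sodium methoxide, C[O-].[Na+]
Why: Transesterification of the aryl lactone by methoxide gives methyl ester 28 and the ring B C2 phenoxide; acidification in the same flask removes both MOM ethers by acetal exchange with methanol under conditions commonly tolerated by prenylated phenols.

## Compound list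

1 | 2-methoxybenzene-1,3-diol | COc1c(O)cccc1O | starting material
2 | 2-methoxy-1,3-bis(methoxymethoxy)benzene | COCOc1cccc(OCOC)c1OC | intermediate
3 | 2-[4-methoxy-3,5-bis(methoxymethoxy)phenyl]-4,4,5,5-tetramethyl-1,3,2-dioxaborolane | COCOc1cc(B2OC(C)(C)C(C)(C)O2)cc(OCOC)c1OC | intermediate
4 | 1-bromo-3-methylbut-2-ene | CC(C)=CCBr | starting material
5 | 2-methoxy-1,3-bis(methoxymethoxy)-5-(3-methylbut-2-enyl)benzene | COCOc1cc(CC=C(C)C)cc(OCOC)c1OC | intermediate
6 | [3-methoxy-2,4-bis(methoxymethoxy)-6-(3-methylbut-2-enyl)phenyl]lithium | [Li]c1c(OCOC)c(OC)c(OCOC)cc1CC=C(C)C | intermediate (not isolated)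
7 | methyl 3-methoxy-2,4-bis(methoxymethoxy)-6-(3-methylbut-2-enyl)benzoate | COC(=O)c1c(OCOC)c(OC)c(OCOC)cc1CC=C(C)C | intermediate
8 | methyl 2,4-dihydroxy-3-methoxy-6-(3-methylbut-2-enyl)benzoate | COC(=O)c1c(O)c(OC)c(O)cc1CC=C(C)C | intermediate
9 | 2-methylbut-3-en-2-ol | CC(C)(O)C=C | starting material
10 | tert-butyl 2-methylbut-3-en-2-yl carbonate | CC(C)(C=C)OC(=O)OC(C)(C)C | intermediate
11 | methyl 2-hydroxy-3-methoxy-4-(2-methylbut-3-en-2-yloxy)-6-(3-methylbut-2-enyl)benzoate | COC(=O)c1c(O)c(OC)c(OC(C)(C)C=C)cc1CC=C(C)C | intermediate
12 | benzene-1,3,5-triol | Oc1cc(O)cc(O)c1 | starting material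
13 | 3,5-bis(methoxymethoxy)phenol | COCOc1cc(O)cc(OCOC)c1 | intermediate
14 | 3,5-bis(methoxymethoxy)phenyl N-isopropylcarbamate | COCOc1cc(OCOC)cc(OC(=O)NC(C)C)c1 | intermediate
15 | 3,5-bis(methoxymethoxy)phenyl N-(tert-butyldimethylsilyl)-N-isopropylcarbamate | COCOc1cc(OCOC)cc(OC(=O)N(C(C)C)[Si](C)(C)C(C)(C)C)c1 | intermediate (not isolated)
16 | 2-lithio derivative of 15 (lithium between the carbamate and a MOM ether) | COCOc1cc(OCOC)c([Li])c(OC(=O)N(C(C)C)[Si](C)(C)C(C)(C)C)c1 | intermediate (not isolated)
17 | 3,5-bis(methoxymethoxy)-2-(trimethylsilyl)phenyl N-(tert-butyldimethylsilyl)-N-isopropylcarbamate | COCOc1cc(OCOC)c([Si](C)(C)C)c(OC(=O)N(C(C)C)[Si](C)(C)C(C)(C)C)c1 | intermediate (not isolated)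
18 | 3,5-bis(methoxymethoxy)-2-(trimethylsilyl)phenyl N-isopropylcarbamate | COCOc1cc(OCOC)c([Si](C)(C)C)c(OC(=O)NC(C)C)c1 | intermediate
19 | 3,5-bis(methoxymethoxy)-2-(trimethylsilyl)phenol | COCOc1cc(OCOC)c([Si](C)(C)C)c(O)c1 | intermediate (not isolated)
20 | 3,5-bis(methoxymethoxy)-2-(trimethylsilyl)phenyl trifluoromethanesulfonate | COCOc1cc(OCOC)c([Si](C)(C)C)c(OS(=O)(=O)C(F)(F)F)c1 | intermediate
21 | 3,5-bis(methoxymethoxy)benzyne (1,2-didehydro-3,5-bis(methoxymethoxy)benzene) | C1#CC(OCOC)=CC(OCOC)=C1 | intermediate (not isolated)
22 | 5-methoxy-1,3-bis(methoxymethoxy)-6-(2-methylbut-3-en-2-yloxy)-8-(3-methylbut-2-enyl)-9H-xanthen-9-one | O=C1c2c(OCOC)cc(OCOC)cc2Oc2c(OC)c(OC(C)(C)C=C)cc(CC=C(C)C)c12 | intermediate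
23 | 5-methoxy-1,3-bis(methoxymethoxy)-7,8-bis(3-methylbut-2-enyl)-7H-xanthene-6,9-dione | O=C1c2c(OCOC)cc(OCOC)cc2OC2=C(OC)C(=O)C(CC=C(C)C)C(CC=C(C)C)=C12 | intermediate (not isolated)
24 | 6-hydroxy-5-methoxy-1,3-bis(methoxymethoxy)-7,8-bis(3-methylbut-2-enyl)-9H-xanthen-9-one | O=C1c2c(OCOC)cc(OCOC)cc2Oc2c(OC)c(O)c(CC=C(C)C)c(CC=C(C)C)c12 | intermediate (precursor of the key step)
25 | 9-hydroperoxy-5-methoxy-1,3-bis(methoxymethoxy)-7,8-bis(3-methylbut-2-enyl)-9H-xanthene-6,9-diol | OOC1(O)c2c(OCOC)cc(OCOC)cc2Oc2c(OC)c(O)c(CC=C(C)C)c(CC=C(C)C)c12 | intermediate (not isolated)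
26 | 7-hydroxy-6-methoxy-1,3-bis(methoxymethoxy)-8,9-bis(3-methylbut-2-enyl)-11H-dibenzo[b,e][1,4]dioxepin-11-one | O=C1Oc2c(CC=C(C)C)c(CC=C(C)C)c(O)c(OC)c2Oc2cc(OCOC)cc(OCOC)c12 | intermediate (product of the key step)
27 | 6,7-dimethoxy-1,3-bis(methoxymethoxy)-8,9-bis(3-methylbut-2-enyl)-11H-dibenzo[b,e][1,4]dioxepin-11-one | O=C1Oc2c(CC=C(C)C)c(CC=C(C)C)c(OC)c(OC)c2Oc2cc(OCOC)cc(OCOC)c12 | intermediate
28 | methyl 2-[2-hydroxy-5,6-dimethoxy-3,4-bis(3-methylbut-2-enyl)phenoxy]-4,6-bis(methoxymethoxy)benzoate | COC(=O)c1c(OCOC)cc(OCOC)cc1Oc1c(O)c(CC=C(C)C)c(CC=C(C)C)c(OC)c1OC | intermediate (not isolated)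
29 | methyl 2,4-dihydroxy-6-[2-hydroxy-5,6-dimethoxy-3,4-bis(3-methylbut-2-enyl)phenoxy]benzoate | COC(=O)c1c(O)cc(O)cc1Oc1c(O)c(CC=C(C)C)c(CC=C(C)C)c(OC)c1OC | target

## Step count and least certain steps

Total step count: 16. Longest linear sequence: 11 steps (steps 1–5, 7, 12–16).

**Step 14 (key step).**
- What may go wrong: hydroperoxide may fail to add to the strongly deactivated carbonyl, because the para phenoxide needed for migration also removes its electrophilicity. Second, the new lactone may undergo perhydrolysis to a peracid, followed by oxidation of the prenyl alkenes or of the electron-rich ring. Simple hydrolytic opening to the hydroxy acid would be repaired by a carbodiimide, since only the C2 oxygen can reach the carboxyl.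
- Fallback (known reactions only; sets out from 11, returns at 29): the oxygen is inserted at the aldehyde level of an open diaryl ether.
  - Heating 11 in toluene (aromatic Claisen shift) should give methyl 2,4-dihydroxy-3-methoxy-5,6-bis(3-methylbut-2-enyl)benzoate F1.
  - MeI and K2CO3 methylate only the hydroxyl not chelated to the ester, giving methyl 2-hydroxy-3,4-dimethoxy-5,6-bis(3-methylbut-2-enyl)benzoate F2.
  - LiAlH4 reduces the ester to 2-(hydroxymethyl)-5,6-dimethoxy-3,4-bis(3-methylbut-2-enyl)phenol F3, and MnO2 oxidises the benzylic alcohol to 2-hydroxy-3,4-dimethoxy-5,6-bis(3-methylbut-2-enyl)benzaldehyde F4.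
  - Ring A comes from commercial methyl 2,4,6-trihydroxybenzoate: MOMCl and i-Pr2NEt give methyl 2-hydroxy-4,6-bis(methoxymethoxy)benzoate F5, and Tf2O with pyridine gives methyl 2,4-bis(methoxymethoxy)-6-(trifluoromethylsulfonyloxy)benzoate F6.
  - A Buchwald–Hartwig-type C–O coupling of F4 with F6 (Pd(OAc)2, t-BuXPhos, K3PO4, toluene, 100 °C) should give methyl 2-[2-formyl-5,6-dimethoxy-3,4-bis(3-methylbut-2-enyl)phenoxy]-4,6-bis(methoxymethoxy)benzoate F7.
  - The acid-catalysed Dakin-type oxidation of alkoxybenzaldehydes (H2O2, catalytic H2SO4, MeOH, rt) converts the formyl group into the aryl formate, which is methanolysed to the C2 phenol. The same acidic methanol cleaves both MOM ethers, so the sequence ends at 29.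
  - Its own weak points are the coupling of two ortho-substituted partners and the exposure of the prenyl groups to acid.

**Step 12.**
- What may go wrong: the aryl anion may be protonated (by unreacted 11) before it reaches the crowded ester, so that the reaction stops at the open diaryl ether. A slow [3,3] shift of the tertiary allyl ether at 65 °C would expose a second phenol to arylation.
- Fallback (sets out from 11 and 20, returns at 22): the two bond formations are separated. O-Arylation with CsF in MeCN at rt, where the solvent protonates the aryl anion, should give methyl 2-[3,5-bis(methoxymethoxy)phenoxy]-3-methoxy-4-(2-methylbut-3-en-2-yloxy)-6-(3-methylbut-2-enyl)benzoate F8. LiTMP in THF at −78 °C then metalates ring A between the ether oxygen and a MOM ether, and the aryllithium closes onto the ester (anionic acyl substitution) to 22.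

**Step 4.**
- What may go wrong: deprotonation at the benzylic, allylic CH2 of the prenyl group instead of the ring C–H, followed by side-chain carboxylation or double-bond migration.
- Fallback (sets out from 5, returns at 8): electrophilic carboxylation instead of metalation. HCl in MeOH gives 2-methoxy-5-(3-methylbut-2-enyl)benzene-1,3-diol F9. Kolbe–Schmitt carboxylation (KHCO3, CO2, glycerol, 120 °C), which can occur only at the two equivalent free positions, gives 2,4-dihydroxy-3-methoxy-6-(3-methylbut-2-enyl)benzoic acid F10. MeI with KHCO3 in DMF esterifies the carboxylate to 8.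

**Step 3.**
- What may go wrong: bond formation at the tertiary terminus of the prenyl palladium intermediate, or double-bond migration, giving isomers that are hard to separate.
- Fallback (sets out from 3, returns at 5): the same coupling with allyl bromide, whose allyl unit is symmetrical, gives 5-allyl-2-methoxy-1,3-bis(methoxymethoxy)benzene F11. Cross-metathesis with 2-methylbut-2-ene (second-generation Grubbs catalyst, CH2Cl2, 40 °C) converts the allyl group into the prenyl group of 5.

**Step 16.**
- What may go wrong: acid-promoted ring closure of the freed C2 phenol onto the neighbouring prenyl double bond (chroman formation), or addition of methanol across the alkenes during acetal cleavage.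
- Fallback (sets out from 27, returns at 29): the order is reversed so that the C2 oxygen is still acylated when acid is present. HCl in MeOH at rt removes the MOM ethers from 27 to give 1,3-dihydroxy-6,7-dimethoxy-8,9-bis(3-methylbut-2-enyl)-11H-dibenzo[b,e][1,4]dioxepin-11-one F12. K2CO3 in MeOH then opens the lactone to 29 under base only.

## Further compounds

F1 | step 14 | methyl 2,4-dihydroxy-3-methoxy-5,6-bis(3-methylbut-2-enyl)benzoate | COC(=O)c1c(O)c(OC)c(O)c(CC=C(C)C)c1CC=C(C)C
F2 | step 14 | methyl 2-hydroxy-3,4-dimethoxy-5,6-bis(3-methylbut-2-enyl)benzoate | COC(=O)c1c(O)c(OC)c(OC)c(CC=C(C)C)c1CC=C(C)C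
F3 | step 14 | 2-(hydroxymethyl)-5,6-dimethoxy-3,4-bis(3-methylbut-2-enyl)phenol | OCc1c(O)c(OC)c(OC)c(CC=C(C)C)c1CC=C(C)C
F4 | step 14 | 2-hydroxy-3,4-dimethoxy-5,6-bis(3-methylbut-2-enyl)benzaldehyde | O=Cc1c(O)c(OC)c(OC)c(CC=C(C)C)c1CC=C(C)C
F5 | step 14 | methyl 2-hydroxy-4,6-bis(methoxymethoxy)benzoate | COC(=O)c1c(O)cc(OCOC)cc1OCOC
F6 | step 14 | methyl 2,4-bis(methoxymethoxy)-6-(trifluoromethylsulfonyloxy)benzoate | COC(=O)c1c(OCOC)cc(OCOC)cc1OS(=O)(=O)C(F)(F)F
F7 | step 14 | methyl 2-[2-formyl-5,6-dimethoxy-3,4-bis(3-methylbut-2-enyl)phenoxy]-4,6-bis(methoxymethoxy)benzoate | COC(=O)c1c(OCOC)cc(OCOC)cc1Oc1c(C=O)c(CC=C(C)C)c(CC=C(C)C)c(OC)c1OC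
F8 | step 12 | methyl 2-[3,5-bis(methoxymethoxy)phenoxy]-3-methoxy-4-(2-methylbut-3-en-2-yloxy)-6-(3-methylbut-2-enyl)benzoate | COC(=O)c1c(Oc2cc(OCOC)cc(OCOC)c2)c(OC)c(OC(C)(C)C=C)cc1CC=C(C)C
F9 | step 4 | 2-methoxy-5-(3-methylbut-2-enyl)benzene-1,3-diol | COc1c(O)cc(CC=C(C)C)cc1O
F10 | step 4 | 2,4-dihydroxy-3-methoxy-6-(3-methylbut-2-enyl)benzoic acid | O=C(O)c1c(O)c(OC)c(O)cc1CC=C(C)C
F11 | step 3 | 5-allyl-2-methoxy-1,3-bis(methoxymethoxy)benzene | COCOc1cc(CC=C)cc(OCOC)c1OC
F12 | step 16 | 1,3-dihydroxy-6,7-dimethoxy-8,9-bis(3-methylbut-2-enyl)-11H-dibenzo[b,e][1,4]dioxepin-11-one | O=C1Oc2c(CC=C(C)C)c(CC=C(C)C)c(OC)c(OC)c2Oc2cc(O)cc(O)c12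
A1 | alternative 1 | methyl 3-[2,3-dimethoxy-6-(methoxymethoxy)-4,5-bis(3-methylbut-2-enyl)phenoxy]prop-2-ynoate | COC(=O)C#COc1c(OCOC)c(CC=C(C)C)c(CC=C(C)C)c(OC)c1OC
A2 | alternative 1 | 1-methoxy-1,3-bis(trimethylsilyloxy)buta-1,3-diene | COC(O[Si](C)(C)C)=CC(=C)O[Si](C)(C)C
A3 | alternative 1 | methyl 2-[2,3-dimethoxy-6-(methoxymethoxy)-4,5-bis(3-methylbut-2-enyl)phenoxy]-4,6-dihydroxybenzoate | COC(=O)c1c(O)cc(O)cc1Oc1c(OCOC)c(CC=C(C)C)c(CC=C(C)C)c(OC)c1OC
A4 | alternative 2 | 2-(trimethylsilyl)ethyl 2-[2-methoxy-3,6-bis(2-methylbut-3-en-2-yloxy)phenoxy]-4,6-bis(methoxymethoxy)benzoate | C[Si](C)(C)CCOC(=O)c1c(OCOC)cc(OCOC)cc1Oc1c(OC(C)(C)C=C)ccc(OC(C)(C)C=C)c1OC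
A5 | alternative 2 | 2-(trimethylsilyl)ethyl 2-[2,5-dihydroxy-6-methoxy-3,4-bis(3-methylbut-2-enyl)phenoxy]-4,6-bis(methoxymethoxy)benzoate | C[Si](C)(C)CCOC(=O)c1c(OCOC)cc(OCOC)cc1Oc1c(O)c(CC=C(C)C)c(CC=C(C)C)c(O)c1OC
A6 | alternative 3 | 2,3-dimethoxy-6-(methoxymethoxy)-4,5-bis(3-methylbut-2-enyl)phenol | Oc1c(OCOC)c(CC=C(C)C)c(CC=C(C)C)c(OC)c1OC
A7 | alternative 3 | 2-[2,3-dimethoxy-6-(methoxymethoxy)-4,5-bis(3-methylbut-2-enyl)phenoxy]-4,6-bis(methoxymethoxy)benzoic acid | O=C(O)c1c(OCOC)cc(OCOC)cc1Oc1c(OCOC)c(CC=C(C)C)c(CC=C(C)C)c(OC)c1OC
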